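Ring C is disconnected across C1–C14 and C10–C11. One enantioselective Diels–Alder reaction of an (E)-2-methylbut-2-enal carrying the C9 oxygen (C2, C1, C10, C9) with an (E,E)-1-silyloxypenta-1,3-diene (C14 to C11) builds the cyclohexene and fixes the contiguous C14 oxygen, the quaternary C1 methyl centre and C10 at once, because their cis/trans pattern is that of a formyl-endo adduct. The C9 oxygen is protected as a p-methoxybenzyl ether so that it can be unmasked oxidatively beside alkenes. Afterwards the alkene is moved to C11=C12, the formyl group receives C3–C7, C9 is turned into the butenolide precursor, a Nozaki–Hiyama–Kishi reaction closes the ten-membered ring, and acylation and epoxidation finish.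

Key step: step 3

Assumption: 2-[(4-methoxybenzyl)oxy]acetaldehyde is taken as a catalogue aldehyde (otherwise it is the ozonolysis product of (Z)-1,4-bis(4-methoxybenzyloxy)but-2-ene).
Remark: briarane numbering (C1–C20) is used for all intermediates.

Step 1
Reactants: 1 2-[(4-methoxybenzyl)oxy]acetaldehyde; 2 2-(triphenyl-λ5-phosphanylidene)propanal
Product: 3 (E)-4-[(4-methoxybenzyl)oxy]-2-methylbut-2-enal
Conditions: toluene, 80 °C
Reagents that add atoms: none
Why: Wittig olefination with a formyl-stabilised ylide, which should be E-selective because the oxaphosphetane equilibrates to the isomer with the formyl group trans to the new substituent.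

Step 2
Reactants: 4 (E)-pent-2-enal
Product: 5 (1E,3E)-1-(tert-butyldimethylsilyloxy)penta-1,3-diene
Conditions: TBSOTf, Et3N, Et2O, 0 °C → rt
Reagents that add atoms: tert-butyldimethylsilyl trifluoromethanesulfonate, CC(C)(C)[Si](C)(C)OS(=O)(=O)C(F)(F)F
Why: Silyl dienol ether formation (O-silylation, then γ-deprotonation); the extended E,E isomer should predominate, and any Z isomer cannot reach the s-cis conformation and is a spectator in step 3.

Step 3
Reactants: 3 (E)-4-[(4-methoxybenzyl)oxy]-2-methylbut-2-enal; 5 (1E,3E)-1-(tert-butyldimethylsilyloxy)penta-1,3-diene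
Product: 6 (1S,2R,5S,6R)-2-(tert-butyldimethylsilyloxy)-6-{[(4-methoxybenzyl)oxy]methyl}-1,5-dimethylcyclohex-3-ene-1-carbaldehyde (ring C: C1 formyl, C14 OTBS, C11 methyl, C10 CH2OPMB)
Conditions: (S)-3,3-diphenyl-1-(o-tolyl)tetrahydro-1H,3H-pyrrolo[1,2-c][1,3,2]oxazaborole·HNTf2 (20 mol %), 5 (2 equiv), CH2Cl2, −78 → −40 °C
Reagents that add atoms: none
Why: The aldehyde of 3 binds to the cationic boron (B–O coordination reinforced by a formyl C–H···O contact), which lowers the LUMO of the s-trans enal, and 5 adds in a concerted, asynchronous, suprafacial [4+2] in which C11–C10 bonding runs ahead of C14–C1 bonding. The closest known reaction type is the oxazaborolidinium-catalysed Diels–Alder reaction of 2-substituted acroleins with 1-silyloxy-1,3-dienes. Ring C (C1, C10, C11, C12, C13, C14) is closed by this intermolecular cycloaddition, both σ-bonds forming on one face of each partner. C1/C10 (C2 trans to C9) follows from the E enal, C11/C14 (methyl cis to OSi) from the E,E diene, C1/C14 (formyl cis to OSi) from the formyl-endo transition state, and the absolute sense from the catalyst, whose aryl group covers one enal face so that the diene should reach the Re face of C1 (assigned by analogy with 2-methyl- and 2-bromoacrolein). The step needs ortho regiochemistry, endo topicity and one enal face: the 1-silyloxy group makes C11 the nucleophilic diene terminus for the enal β-carbon C10, the α-methyl group prefers the exo position, and the rigid catalyst–aldehyde complex supplies the facial bias.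

Step 4
Reactants: 6 ring-C aldehyde with C12=C13
Product: 7 (1S,2R,6R)-2-(tert-butyldimethylsilyloxy)-6-{[(4-methoxybenzyl)oxy]methyl}-1,5-dimethylcyclohex-4-ene-1-carbaldehyde (C11=C12 isomer)
Conditions: RuHCl(CO)(PPh3)3 (5 mol %), toluene, 80 °C
Reagents that add atoms: none
Why: Metal-hydride alkene isomerisation (insertion, then β-hydride elimination) to the more stable trisubstituted C11=C12 olefin; ruthenium should add at C12 and hydrogen at C13 because C13 is screened by the C14 silyl ether and the C1 quaternary centre, and the C11 stereocentre is erased by design.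

Step 5
Reactants: 7 C11=C12 aldehyde
Product: 8 (2S)-vinyl carbinol (7 with the formyl group converted into C2H(OH)–CH=CH2; O2 syn to O14)
Conditions: CH2=CHMgBr, THF, −78 → −40 °C
Reagents that add atoms: vinylmagnesium bromide, C=C[Mg]Br
Why: Grignard 1,2-addition to a non-enolisable neopentyl aldehyde; under non-chelating conditions the carbonyl oxygen should turn away from the axial C14 silyloxy group and the vinyl group should enter anti to the C1–C10 bond, between the C1 methyl group and C14–H, which gives the 2S carbinol.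

Step 6
Reactants: 8 (2S)-vinyl carbinol
Product: 9 C2 triethylsilyl ether of 8
Conditions: TESOTf, 2,6-lutidine, CH2Cl2, −78 → 0 °C
Reagents that add atoms: triethylsilyl trifluoromethanesulfonate, CC[Si](CC)(CC)OS(=O)(=O)C(F)(F)F
Why: Silylation of a hindered alcohol with a silyl triflate and a weak base, which avoids the alkoxide that could trigger 1,3-silyl migration from O14.

Step 7
Reactants: 10 but-2-yn-1-ol
Product: 12 (Z)-3-iodobut-2-en-1-ol, via cyclic alkenylaluminate 11 (not isolated)
Conditions: NaAlH2(OCH2CH2OMe)2, THF, 0 °C → rt; then I2, −78 °C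
Reagents that add atoms: iodine, II; sodium bis(2-methoxyethoxy)aluminium dihydride (in 11 only), [Na+].[AlH2-](OCCOC)OCCOC
Why: Alkoxide-directed trans-hydroalumination of a propargylic alcohol places aluminium on C3 cis to the carbinol carbon, and iodinolysis with retention gives the Z alkenyl iodide.

Step 8
Reactants: 12 (Z)-3-iodobut-2-en-1-ol
Product: 13 tert-butyl{[(2Z)-3-iodobut-2-en-1-yl]oxy}dimethylsilane
Conditions: TBSCl, imidazole, DMF, rt
Reagents that add atoms: tert-butyldimethylsilyl chloride, CC(C)(C)[Si](C)(C)Cl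
Why: Standard imidazole-promoted silylation of a primary alcohol.

Step 9
Reactants: 9 C2 triethylsilyl ether; 13 Z alkenyl iodide
Product: 15 coupled product with the C3–C7 chain C2H(OTES)–CH2CH2–C(CH3)=CH–CH2OTBS (5Z), via B-alkyl-9-BBN adduct 14 (not isolated)
Conditions: 9-BBN, THF, rt; then 13, Pd(dppf)Cl2 (5 mol %), AsPh3, Cs2CO3, DMF/H2O, rt
Reagents that add atoms: 9-borabicyclo[3.3.1]nonane (in 14 only), B1C2CCCC1CCC2
Why: B-alkyl Suzuki–Miyaura coupling: 9-BBN hydroborates only the terminal vinyl group (boron on C4, the trisubstituted C11=C12 being inert), and the palladium-catalysed coupling forms C4–C5 with retention of the Z geometry.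

Step 10
Reactants: 15 coupled product
Product: 16 C9 primary alcohol (15 without the p-methoxybenzyl group)
Conditions: DDQ, CH2Cl2/pH 7 buffer, 0 °C
Reagents that add atoms: none
Why: Oxidative cleavage of a p-methoxybenzyl ether through the benzylic oxocarbenium ion, which leaves silyl ethers and trisubstituted alkenes untouched.

Step 11
Reactants: 16 C9 primary alcohol
Product: 19 propargylic alcohol C9–C8≡C17–C19H2OH, via C9 triflate 17 (not isolated), via O-trimethylsilyl alkyne 18 (not isolated)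
Conditions: Tf2O, 2,6-lutidine, CH2Cl2, −78 °C; then LiC≡CCH2OSiMe3 (from the alkyne and n-BuLi), THF/DMPU, −78 → −20 °C; then K2CO3, MeOH, 0 °C
Reagents that add atoms: trimethyl(prop-2-yn-1-yloxy)silane, C#CCO[Si](C)(C)C; trifluoromethanesulfonic anhydride (in 17 only), O=S(=O)(C(F)(F)F)OS(=O)(=O)C(F)(F)F
Why: SN2 alkylation of a lithium acetylide by a primary triflate (the leaving group of choice for a β-branched carbon), followed by methanolysis of the labile trimethylsilyl ether.

Step 12
Reactants: 19 propargylic alcohol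
Product: 21 (Z)-alkenyl iodide C9–C8(I)=C17(CH3)–C19H2OH with iodine cis to CH2OH, via oxamagnesacycle 20 (not isolated)
Conditions: MeMgBr, CuI (20 mol %), THF, −20 °C → rt; then I2, −78 → 0 °C
Reagents that add atoms: methylmagnesium bromide, C[Mg]Br; iodine, II
Why: Copper-catalysed anti-carbomagnesiation of a propargylic alkoxide (Duboudin-type) puts the methyl group on C17 and magnesium on C8 in a five-membered chelate, and iodinolysis with retention fixes the tetrasubstituted alkene geometry.

Step 13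
Reactants: 21 (Z)-alkenyl iodide alcohol
Product: 22 (Z)-3-iodo-2-methylacrylic acid (C19 carboxylic acid of 21)
Conditions: TEMPO (cat.), PhI(OAc)2, MeCN/H2O, rt
Reagents that add atoms: water, O
Why: Oxoammonium-mediated oxidation of a primary alcohol through the aldehyde hydrate to the acid, without touching silyl ethers or the alkene geometry.

Step 14
Reactants: 22 C19 carboxylic acid
Product: 23 methyl ester of 22
Conditions: Me3SiCHN2, PhMe/MeOH, 0 °C
Reagents that add atoms: (trimethylsilyl)diazomethane, C[Si](C)(C)C=[N+]=[N-]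
Why: Neutral esterification of a carboxylic acid by a diazoalkane.

Step 15
Reactants: 23 methyl ester
Product: 24 diol with free C2–OH and C7–OH (C14–OTBS retained)
Conditions: HF·pyridine, pyridine, THF, 0 °C
Reagents that add atoms: none
Why: Fluoride desilylation graded by lability: the triethylsilyl ether and the primary allylic TBS ether cleave, the hindered secondary C14 TBS ether does not.

Step 16
Reactants: 24 diol
Product: 25 (Z)-enal (24 oxidised at C7, C2–OH free)
Conditions: MnO2, CH2Cl2, rt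
Reagents that add atoms: none
Why: MnO2 oxidises only the allylic primary alcohol and should preserve the Z geometry of the enal.

Step 17
Reactants: 25 (Z)-enal bearing the alkenyl iodide
Product: 27 macrocyclic butenolide (7R) with free C2–OH, C14–OTBS and C11=C12, via chromium alkoxide 26 (not isolated)
Conditions: CrCl2 (10 equiv), NiCl2 (cat.), DMSO, rt, 0.003 M, slow addition
Reagents that add atoms: chromium dichloride (in 26 only), Cl[Cr]Cl
Why: Intramolecular Nozaki–Hiyama–Kishi reaction: zerovalent nickel inserts into the C8–I bond, transmetalation gives the alkenylchromium with retention, and 1,2-addition to the C7 aldehyde closes the ten-membered ring, the alkoxide then lactonising onto the cis ester; C7 is set under substrate control and is expected to form with the new C–O bond syn to the C2 oxygen, which has to be confirmed.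

Step 18
Reactants: 27 macrocyclic butenolide
Product: 28 C2 butanoate of 27
Conditions: (PrCO)2O, Et3N, DMAP, CH2Cl2, rt
Reagents that add atoms: butanoic anhydride, CCCC(=O)OC(=O)CCC
Why: DMAP-catalysed acylation of the only free hydroxyl group.

Step 19
Reactants: 28 C2 butanoate
Product: 29 C14 alcohol of 28
Conditions: HF·pyridine, THF, 0 °C → rt
Reagents that add atoms: none
Why: Unbuffered fluoride cleavage of the hindered secondary silyl ether under acidic conditions that spare the esters and the butenolide and disfavour acyl migration.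

Step 20
Reactants: 29 C14 alcohol
Product: 30 C14 acetate of 29 (the 11,12-deoxy target)
Conditions: Ac2O, pyridine, DMAP, CH2Cl2, 0 °C → rt
Reagents that add atoms: acetic anhydride, CC(=O)OC(C)=O
Why: DMAP-catalysed acetylation of the axial secondary alcohol, fast enough with excess anhydride to precede 1,3-acyl migration from O2.

Step 21
Reactants: 30 C14 acetate
Product: 31 target CNP0220791.1
Conditions: 1,2:4,5-di-O-isopropylidene-D-erythro-2,3-hexodiulo-2,6-pyranose (D-fructose-derived ketone, 0.3 equiv), Oxone (2KHSO5·KHSO4·K2SO4), K2CO3, Bu4NHSO4, MeCN/CH2(OMe)2/aq. Na2B4O7, 0 °C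
Reagents that add atoms: potassium peroxymonosulfate, [K+].[O-]S(=O)(=O)OO
Why: Shi epoxidation: the chiral dioxirane should react through the spiro transition state with the most electron-rich alkene C11=C12 (C5=C6 is deactivated by the allylic lactone oxygen, C8=C17 is conjugated) and, by analogy with 1-substituted cyclohexenes, deliver oxygen to the face syn to the C1 methyl group, giving 11S,12R under reagent control.

Compound list
1 | 2-[(4-methoxybenzyl)oxy]acetaldehyde | O=CCOCc1ccc(OC)cc1 | starting material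
2 | 2-(triphenyl-λ5-phosphanylidene)propanal | CC(C=O)=P(c1ccccc1)(c1ccccc1)c1ccccc1 | starting material
3 | (E)-4-[(4-methoxybenzyl)oxy]-2-methylbut-2-enal | O=C/C(C)=C/COCc1ccc(OC)cc1 | intermediate
4 | (E)-pent-2-enal | CC/C=C/C=O | starting material
5 | (1E,3E)-1-(tert-butyldimethylsilyloxy)penta-1,3-diene | C/C=C/C=C/O[Si](C)(C)C(C)(C)C | intermediate
6 | (1S,2R,5S,6R)-2-(tert-butyldimethylsilyloxy)-6-{[(4-methoxybenzyl)oxy]methyl}-1,5-dimethylcyclohex-3-ene-1-carbaldehyde | C(OCc1ccc(OC)cc1)[C@@H]2[C@@H](C)C=C[C@@H](O[Si](C)(C)C(C)(C)C)[C@]2(C=O)C | intermediate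
7 | (1S,2R,6R)-2-(tert-butyldimethylsilyloxy)-6-{[(4-methoxybenzyl)oxy]methyl}-1,5-dimethylcyclohex-4-ene-1-carbaldehyde | C(OCc1ccc(OC)cc1)[C@@H]2C(C)=CC[C@@H](O[Si](C)(C)C(C)(C)C)[C@]2(C=O)C | intermediate
8 | (2S)-vinyl carbinol of 7 (C2H(OH)–CH=CH2) | C(OCc1ccc(OC)cc1)[C@@H]2C(C)=CC[C@@H](O[Si](C)(C)C(C)(C)C)[C@]2([C@@H](O)C=C)C | intermediate
9 | C2 triethylsilyl ether of 8 | C(OCc1ccc(OC)cc1)[C@@H]2C(C)=CC[C@@H](O[Si](C)(C)C(C)(C)C)[C@]2([C@@H](O[Si](CC)(CC)CC)C=C)C | intermediate
10 | but-2-yn-1-ol | CC#CCO | starting material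
11 | sodium cyclic alkenyl(alkoxy)aluminate from 10 (2,5-dihydro-1,2-oxaluminole) | CC1=CCO[Al-]1(OCCOC)OCCOC.[Na+] | intermediate
12 | (Z)-3-iodobut-2-en-1-ol | C/C(I)=C/CO | intermediate
13 | tert-butyl{[(2Z)-3-iodobut-2-en-1-yl]oxy}dimethylsilane | C/C(I)=C/CO[Si](C)(C)C(C)(C)C | intermediate
14 | B-alkyl-9-BBN adduct of 9 (boron on C4) | C(OCc1ccc(OC)cc1)[C@@H]2C(C)=CC[C@@H](O[Si](C)(C)C(C)(C)C)[C@]2([C@@H](O[Si](CC)(CC)CC)CCB3C4CCCC3CCC4)C | intermediate
15 | Suzuki product: 9 extended to C2H(OTES)–CH2CH2–C(CH3)=CH–CH2OTBS (5Z) | C(OCc1ccc(OC)cc1)[C@@H]2C(C)=CC[C@@H](O[Si](C)(C)C(C)(C)C)[C@]2([C@@H](O[Si](CC)(CC)CC)CC/C(C)=C\CO[Si](C)(C)C(C)(C)C)C | intermediate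
16 | C9 primary alcohol | OC[C@@H]1C(C)=CC[C@@H](O[Si](C)(C)C(C)(C)C)[C@]1([C@@H](O[Si](CC)(CC)CC)CC/C(C)=C\CO[Si](C)(C)C(C)(C)C)C | intermediate
17 | C9 trifluoromethanesulfonate of 16 | FC(F)(F)S(=O)(=O)OC[C@@H]1C(C)=CC[C@@H](O[Si](C)(C)C(C)(C)C)[C@]1([C@@H](O[Si](CC)(CC)CC)CC/C(C)=C\CO[Si](C)(C)C(C)(C)C)C | intermediate
18 | O-trimethylsilyl alkyne C9–C≡C–CH2OSiMe3 | C[Si](C)(C)OCC#CC[C@@H]1C(C)=CC[C@@H](O[Si](C)(C)C(C)(C)C)[C@]1([C@@H](O[Si](CC)(CC)CC)CC/C(C)=C\CO[Si](C)(C)C(C)(C)C)C | intermediate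
19 | propargylic alcohol C9–C8≡C17–C19H2OH | OCC#CC[C@@H]1C(C)=CC[C@@H](O[Si](C)(C)C(C)(C)C)[C@]1([C@@H](O[Si](CC)(CC)CC)CC/C(C)=C\CO[Si](C)(C)C(C)(C)C)C | intermediate
20 | five-membered oxamagnesacycle (C8–Mg–O19) | CC1=C(C[C@@H]2C(C)=CC[C@@H](O[Si](C)(C)C(C)(C)C)[C@]2([C@@H](O[Si](CC)(CC)CC)CC/C(C)=C\CO[Si](C)(C)C(C)(C)C)C)[Mg]OC1 | intermediate
21 | (Z)-alkenyl iodide C9–C8(I)=C17(CH3)–C19H2OH | OC/C(C)=C(\I)C[C@@H]1C(C)=CC[C@@H](O[Si](C)(C)C(C)(C)C)[C@]1([C@@H](O[Si](CC)(CC)CC)CC/C(C)=C\CO[Si](C)(C)C(C)(C)C)C | intermediate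
22 | C19 carboxylic acid of 21 | OC(=O)/C(C)=C(\I)C[C@@H]1C(C)=CC[C@@H](O[Si](C)(C)C(C)(C)C)[C@]1([C@@H](O[Si](CC)(CC)CC)CC/C(C)=C\CO[Si](C)(C)C(C)(C)C)C | intermediate
23 | methyl ester of 22 | COC(=O)/C(C)=C(\I)C[C@@H]1C(C)=CC[C@@H](O[Si](C)(C)C(C)(C)C)[C@]1([C@@H](O[Si](CC)(CC)CC)CC/C(C)=C\CO[Si](C)(C)C(C)(C)C)C | intermediate
24 | C2,C7 diol | COC(=O)/C(C)=C(\I)C[C@@H]1C(C)=CC[C@@H](O[Si](C)(C)C(C)(C)C)[C@]1([C@@H](O)CC/C(C)=C\CO)C | intermediate
25 | (Z)-enal with C7 formyl group | COC(=O)/C(C)=C(\I)C[C@@H]1C(C)=CC[C@@H](O[Si](C)(C)C(C)(C)C)[C@]1([C@@H](O)CC/C(C)=C\C=O)C | intermediate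
26 | C7 chromium alkoxide of the ring-closed hydroxy ester | O[C@H]1CC/C(C)=C\[C@@H](O[Cr](Cl)Cl)/C(=C(/C)C(=O)OC)C[C@@H]2C(C)=CC[C@@H](O[Si](C)(C)C(C)(C)C)[C@@]12C | intermediate
27 | macrocyclic butenolide (2S,7R), C2–OH free, C14–OTBS, C11=C12 | O[C@H]1CC/C(C)=C\[C@H]2OC(=O)C(C)=C2C[C@@H]2C(C)=CC[C@@H](O[Si](C)(C)C(C)(C)C)[C@@]12C | intermediate
28 | C2 butanoate of 27 | CCCC(=O)O[C@H]1CC/C(C)=C\[C@H]2OC(=O)C(C)=C2C[C@@H]2C(C)=CC[C@@H](O[Si](C)(C)C(C)(C)C)[C@@]12C | intermediate
29 | C14 alcohol of 28 | CCCC(=O)O[C@H]1CC/C(C)=C\[C@H]2OC(=O)C(C)=C2C[C@@H]2C(C)=CC[C@@H](O)[C@@]12C | intermediate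
30 | C14 acetate of 29 (11,12-deoxy target) | CCCC(=O)O[C@H]1CC/C(C)=C\[C@H]2OC(=O)C(C)=C2C[C@@H]2C(C)=CC[C@@H](OC(C)=O)[C@@]12C | intermediate
31 | CNP0220791.1 | CCCC(=O)O[C@H]1CC/C(C)=C\[C@H]2OC(=O)C(C)=C2C[C@@H]2[C@]3(C)O[C@@H]3C[C@@H](OC(C)=O)[C@@]12C | target

Total step count: 21. Longest linear sequence: 18 steps (steps 1, 3–6 and 9–21).

Steps most likely to fail

Step 3 (Diels–Alder). The α,β-disubstituted enal may react too slowly at low temperature, so that the acidic catalyst consumes the silyl dienol ether by desilylation or carbonyl addition, or the endo/exo and facial discrimination may be incomplete. The fallback sets out from 3 and 5 and comes back at 6, and moves enantiocontrol from the catalyst to a resolution. The cycloaddition is promoted by Me2AlCl (CH2Cl2, −78 °C) without a chiral catalyst, which should give the racemic endo adduct, that is 6 together with the enantiomer of 6 F1. Condensation of the mixture with (1R,2R)-N,N′-dimethyl-1,2-diphenylethane-1,2-diamine (4 Å sieves, Et2O) gives two diastereomeric imidazolidines, the aminal of 6 F2 and the aminal of the enantiomer F3, which are separated by chromatography. Brief hydrolysis of F2 (AcOH/H2O/THF) returns 6.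

Step 4 (alkene isomerisation). Hydride insertion may run toward C14, giving the silyl enol ether, or continue to the tetrasubstituted C10=C11 position with loss of the C10 stereocentre. The fallback sets out from 6 and comes back at 9, and moves the double bond stepwise after the formyl group has been elaborated. Vinylmagnesium bromide addition to 6 gives the C12=C13 vinyl carbinol F4, and TESOTf/2,6-lutidine gives its triethylsilyl ether F5. mCPBA (NaHCO3, CH2Cl2, 0 °C) should epoxidise the cis-disubstituted ring alkene, not the terminal vinyl group, from the face opposite the C14 silyl ether and the C11 methyl group, giving the 12,13-epoxide F6. Et2Al(TMP) (toluene, 0 °C) removes the syn hydrogen at C11 and opens the epoxide to the allylic alcohol F7 (C11=C12, C13–OH). Acetylation gives the allylic acetate F8, and Pd(PPh3)4/LiBHEt3 delivers hydride to the less hindered C13 end of the π-allyl complex, which gives 9.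

Step 17 (Nozaki–Hiyama–Kishi closure). Closure of the strained ten-membered ring may be slower than protodeiodination or oligomerisation of the ester-bearing alkenylchromium, and the aldehyde face that is attacked is fixed only by the folding of the chain. The fallback sets out from 21 and comes back at 27, and separates ring closure from lactone formation. Silylation of 21 (TBDPSCl, imidazole) gives the C19 tert-butyldiphenylsilyl ether F9. HF·pyridine/pyridine at 0 °C removes only the triethylsilyl and primary TBS groups to give the diol F10, and MnO2 gives the (Z)-enal F11. The chromium/nickel closure of this more electron-rich alkenyl iodide gives the macrocyclic C7 carbinol F12, and TBAF frees C19 to give the ene-triol F13. TEMPO/PhI(OAc)2 then oxidises the primary allylic alcohol through the lactol to the butenolide 27.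

Further compounds
F1 | step 3 | enantiomer of 6 | C(OCc1ccc(OC)cc1)[C@H]2[C@H](C)C=C[C@H](O[Si](C)(C)C(C)(C)C)[C@@]2(C=O)C
F2 | step 3 | (4R,5R)-1,3-dimethyl-4,5-diphenylimidazolidine (aminal) of 6 | C(OCc1ccc(OC)cc1)[C@@H]2[C@@H](C)C=C[C@@H](O[Si](C)(C)C(C)(C)C)[C@]2(C3N(C)[C@H](c4ccccc4)[C@@H](c4ccccc4)N3C)C
F3 | step 3 | (4R,5R)-1,3-dimethyl-4,5-diphenylimidazolidine (aminal) of the enantiomer of 6 | C(OCc1ccc(OC)cc1)[C@H]2[C@H](C)C=C[C@H](O[Si](C)(C)C(C)(C)C)[C@@]2(C3N(C)[C@H](c4ccccc4)[C@@H](c4ccccc4)N3C)C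
F4 | step 4 | (2S)-vinyl carbinol of 6 (C12=C13 retained) | C(OCc1ccc(OC)cc1)[C@@H]2[C@@H](C)C=C[C@@H](O[Si](C)(C)C(C)(C)C)[C@]2([C@@H](O)C=C)C
F5 | step 4 | C2 triethylsilyl ether of F4 | C(OCc1ccc(OC)cc1)[C@@H]2[C@@H](C)C=C[C@@H](O[Si](C)(C)C(C)(C)C)[C@]2([C@@H](O[Si](CC)(CC)CC)C=C)C
F6 | step 4 | 12,13-epoxide of F5 (oxygen trans to the C14 silyl ether) | C(OCc1ccc(OC)cc1)[C@@H]2[C@@H](C)[C@@H]3O[C@@H]3[C@@H](O[Si](C)(C)C(C)(C)C)[C@]2([C@@H](O[Si](CC)(CC)CC)C=C)C
F7 | step 4 | allylic alcohol (C11=C12, C13–OH trans to the C14 silyl ether) | C(OCc1ccc(OC)cc1)[C@@H]2C(C)=C[C@H](O)[C@@H](O[Si](C)(C)C(C)(C)C)[C@]2([C@@H](O[Si](CC)(CC)CC)C=C)C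
F8 | step 4 | C13 acetate of F7 | C(OCc1ccc(OC)cc1)[C@@H]2C(C)=C[C@H](OC(C)=O)[C@@H](O[Si](C)(C)C(C)(C)C)[C@]2([C@@H](O[Si](CC)(CC)CC)C=C)C
F9 | step 17 | C19 tert-butyldiphenylsilyl ether of 21 | CC(C)(C)[Si](c1ccccc1)(c1ccccc1)OC/C(C)=C(\I)C[C@@H]2C(C)=CC[C@@H](O[Si](C)(C)C(C)(C)C)[C@]2([C@@H](O[Si](CC)(CC)CC)CC/C(C)=C\CO[Si](C)(C)C(C)(C)C)C
F10 | step 17 | C2,C7 diol of F9 | CC(C)(C)[Si](c1ccccc1)(c1ccccc1)OC/C(C)=C(\I)C[C@@H]2C(C)=CC[C@@H](O[Si](C)(C)C(C)(C)C)[C@]2([C@@H](O)CC/C(C)=C\CO)C
F11 | step 17 | (Z)-enal of F10 (C7 formyl group) | CC(C)(C)[Si](c1ccccc1)(c1ccccc1)OC/C(C)=C(\I)C[C@@H]2C(C)=CC[C@@H](O[Si](C)(C)C(C)(C)C)[C@]2([C@@H](O)CC/C(C)=C\C=O)C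
F12 | step 17 | macrocyclic C7 carbinol with C19 silyl ether | O[C@H]1CC/C(C)=C\[C@@H](O)/C(=C(/C)CO[Si](c3ccccc3)(c3ccccc3)C(C)(C)C)C[C@@H]2C(C)=CC[C@@H](O[Si](C)(C)C(C)(C)C)[C@@]12C
F13 | step 17 | macrocyclic ene-triol (C2–OH, C7–OH, C19–OH) | O[C@H]1CC/C(C)=C\[C@@H](O)/C(=C(/C)CO)C[C@@H]2C(C)=CC[C@@H](O[Si](C)(C)C(C)(C)C)[C@@]12C
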